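Late in a run, target made early has stood longest, and it is this target that has had time to become over-reaction product. For that first-order step taken by itself, the share asked for is a question of age, not of amount.

| setting | south | gamma | beta | alpha | theta | zeta |
|---|---|---|---|---|---|---|
| substrate | 0.25 M | 0.25 M | 0.40 M | 0.60 M | 0.80 M | 1.2 M |
| reagent | 1.7 M | 1.16 M | 1.16 M | 1.16 M | 1.16 M | 1.16 M |
| remark | run made earlier |  |  |  |  |  |
| time |  | 15 min | 15 min | 15 min | 15 min | 15 min |

south run (percent of the substrate charged)

| time / min | target / % | over-reaction product / % |
|---|---|---|
| 0.250 | 0.7 | 0 |
| 0.417 | 1.0 | 0 |
| 0.667 | 2.2 | 0 |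
| 1.00 | 4.1 | 0.8 |
| 2.00 | 10.2 | 0 |
| 3.00 | 17.0 | 0.6 |

(scatter of a reading: 0.5 percentage points)

- what may be going on: substrate + reagent <-> intermediate; intermediate <-> target + released group; target -> over-reaction product
- "hardly changes" means that all values lie within two and a half points (for a concentration: within two and a half percent of the largest)

- share of target in all that became target or over-reaction product for gamma, beta, alpha, theta, zeta, in this order
- how that number moves from the first to the last of them (hardly changes / falls all the way / rises, then falls / falls, then rises / rises all the way)

Take first the main step alone. Target turns into over-reaction product by a first-order step with a constant k, the over-reaction constant. The south run gives it as the over-reaction product formed divided by the area under the target curve up to 3.00 min: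

area = 0.228 min (as a fraction of the charge)

k = 0.6 % / area = 0.0263 min⁻¹

This is a rough reading, since 0.6 % stands against a scatter of 0.5 percentage points.

Replacing the spread of ages by their mean a gives the rule:

share = exp(−k·a)

If target forms evenly over the run, a = t/2 = 7.50 min, and the share is 82.1 %. The exact average for even forming differs from this by 0.53 points, so the mean is good enough.

Now add the slowing of the forming. The south run's late slope, scaled to 1.16 M of reagent, gives a forming rate constant, with the reagent treated as pseudo-first-order:

λ = 0.0464 min⁻¹

Forming that decays at this rate is weighted towards early times, so for gamma:

a = 8.36 min, share = 80.3 %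

Then add the rest. Gamma's substrate charge is 21.6 % of its reagent charge, but zeta's is 103 %, which makes reagent the limiting reagent in zeta. This reckoning commits to about 80.3 % for gamma and gives no figure for the rest of the row.

The forecast gives 84 %, 83.8 %, 83.6 %, 83.4 % and 83 %, and calls the shape "hardly changes". It stands on the same ground, that “the share depends on the target's mean age”; its level is higher than the reckoning here, and its row falls by 1 point from first to last.

    substrate + reagent ⇌ intermediate (K = 1.17 L mol⁻¹, k = 0.00709 L mol⁻¹ s⁻¹)
    intermediate ⇌ target + released group (K = 0.310 M, k = 0.00265 s⁻¹)
    target → over-reaction product (k = 4.74 × 10⁻⁴ s⁻¹)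

The flask gives 77.5 %, 76.8 %, 76.0 %, 75.5 % and 74.6 %: the share falls all the way, by 2.9 points in all. At 15.0 min gamma holds 0.130 M of released group and zeta 0.345 M. Read through the rule with the south-run reading k = 0.0263 min⁻¹, gamma's share corresponds to an apparent target age of 9.69 min, and zeta's share to a longer apparent age of 11.1 min.

(The runs were generated by integration from invented constants, and the scatter is random.)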